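**Retrosynthetic overview** (upper flavan = rings A, C, B; lower flavan = rings D, F, E; usual flavan locants, primes for ring B)
1. Feature: in ring B the two carbon-bearing atoms C1' (to C2) and C6' (to lower C8) are neighbours and O3'/O4' lie on the opposite edge, so ring B is an alkyne (C1'–C6') plus a symmetric 2,3-dioxygenated butadiene (C2'–C5').
2. Disconnections, backwards: ring C at O1–C8a (Pd-catalysed aryl ether closure); the C2 carbinol from the C2 ketone (Felkin–Anh hydride); ring B by Diels–Alder addition and DDQ dehydrogenation; the ynone at C2–C1' by acetylide acylation of a Weinreb amide; the alkyne at lower C8 by Sonogashira coupling.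
3. Ring order: rings D, F, E come intact from (−)-epicatechin and ring A from 5-bromoresorcinol; ring B is built in steps 13–14; ring C is closed last, in step 16.
4. Stereocentres: lower C2/C3 from epicatechin; upper C3 from methyl (R)-glycidate; upper C2 by reduction under control of C3.
5. The diene carries tert-butyldimethylsilyl groups, so the catechol oxygens stay protected through hydride and base and are freed with O3 in one fluoride step.

Key step: step 13

Assumption: the C6'–C8 biaryl axis has three ortho substituents and is treated as not configurationally fixed, as the target is drawn without an axial descriptor; rotamers about it are not counted as stereoisomers.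

**Step 1**
Reactants: 1 (−)-epicatechin
Product: 2 5,7,3',4'-tetra-O-benzyl-(−)-epicatechin
Conditions: BnBr (4.4 equiv), K2CO3, DMF, 0 °C to rt, argon
Reagents that add atoms: benzyl bromide, BrCc1ccccc1
Why: Williamson etherification in which carbonate deprotonates only the four phenols, so the aliphatic 3-OH stays free and no stereocentre is touched.

**Step 2**
Reactants: 2 5,7,3',4'-tetra-O-benzyl-(−)-epicatechin
Product: 3 3,5,7,3',4'-penta-O-benzyl-(−)-epicatechin
Conditions: NaH, BnBr, Bu4NI (cat.), DMF, 0 °C to rt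
Reagents that add atoms: benzyl bromide, BrCc1ccccc1
Why: Williamson etherification of the secondary alkoxide; with no free phenol left, C2 cannot epimerize through a quinone methide.

**Step 3**
Reactants: 3 3,5,7,3',4'-penta-O-benzyl-(−)-epicatechin
Product: 4 8-iodo-3,5,7,3',4'-penta-O-benzylepicatechin
Conditions: NIS (1.05 equiv), DMF, −20 to 0 °C, dark
Reagents that add atoms: N-iodosuccinimide, O=C1CCC(=O)N1I
Why: Electrophilic aromatic iodination of the phloroglucinol-type ring D, expected at C8 as in the halogenation of 5,7-di-O-benzyl flavans with N-halosuccinimides, because C6 is flanked by two benzyloxy groups.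

**Step 4**
Reactants: 4 8-iodo-3,5,7,3',4'-penta-O-benzylepicatechin; 5 trimethylsilylacetylene
Product: 6 8-[(trimethylsilyl)ethynyl]-3,5,7,3',4'-penta-O-benzylepicatechin
Conditions: PdCl2(PPh3)2 (5 mol %), CuI (10 mol %), Et3N/THF, 60 °C
Reagents that add atoms: none
Why: Sonogashira coupling; the aryl iodide adds oxidatively despite two ortho oxygens and the rod-like alkyne meets little steric resistance at C8.

**Step 5**
Reactants: 6 8-[(trimethylsilyl)ethynyl]-3,5,7,3',4'-penta-O-benzylepicatechin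
Product: 7 8-ethynyl-3,5,7,3',4'-penta-O-benzylepicatechin
Conditions: K2CO3 (0.2 equiv), MeOH/THF, rt
Reagents that add atoms: none
Why: Base-catalysed methanolysis of the alkynyl C–Si bond (protodesilylation), which leaves benzyl ethers untouched.

**Step 6**
Reactants: 8 5-bromoresorcinol
Product: 9 1,3-bis(benzyloxy)-5-bromobenzene
Conditions: BnBr (2.2 equiv), K2CO3, acetone, reflux
Reagents that add atoms: benzyl bromide, BrCc1ccccc1
Why: Williamson etherification of both phenols.

**Step 7**
Reactants: 9 1,3-bis(benzyloxy)-5-bromobenzene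
Product: 10 1,5-bis(benzyloxy)-3-bromo-2-iodobenzene
Conditions: NIS (1.0 equiv), MeCN, rt, dark
Reagents that add atoms: N-iodosuccinimide, O=C1CCC(=O)N1I
Why: Electrophilic aromatic iodination at the position ortho to one benzyloxy group and para to the other (between Br and OBn), the usual site of attack in 1-bromo-3,5-dialkoxybenzenes.

**Step 8**
Reactants: 10 1,5-bis(benzyloxy)-3-bromo-2-iodobenzene; 11 methyl (R)-glycidate
Product: 13 methyl (2R)-3-[2,4-bis(benzyloxy)-6-bromophenyl]-2-hydroxypropanoate, via arylmagnesium chloride 12 (not isolated)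
Conditions: iPrMgCl·LiCl, THF, −40 °C; then CuI (10 mol %), 11, −40 to −20 °C; then 1 M HCl
Reagents that add atoms: none
Why: Iodine–magnesium exchange is much faster than bromine–magnesium exchange; the copper-catalysed Grignard opening of the epoxide (organocuprate SN2 at the CH2 terminus) leaves the C2–O bond intact, so the (R) centre of the glycidate becomes the (R) centre of the hydroxy ester.

**Step 9**
Reactants: 13 methyl (2R)-3-[2,4-bis(benzyloxy)-6-bromophenyl]-2-hydroxypropanoate
Product: 14 methyl (2R)-3-[2,4-bis(benzyloxy)-6-bromophenyl]-2-[(tert-butyldimethylsilyl)oxy]propanoate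
Conditions: TBSCl, imidazole, DMF, rt
Reagents that add atoms: tert-butyldimethylsilyl chloride, CC(C)(C)[Si](C)(C)Cl
Why: Imidazole-promoted O-silylation of the secondary alcohol, which installs the non-chelating group needed for the later reduction.

**Step 10**
Reactants: 14 methyl (2R)-3-[2,4-bis(benzyloxy)-6-bromophenyl]-2-[(tert-butyldimethylsilyl)oxy]propanoate
Product: 15 (2R)-3-[2,4-bis(benzyloxy)-6-bromophenyl]-2-[(tert-butyldimethylsilyl)oxy]-N-methoxy-N-methylpropanamide
Conditions: MeNHOMe·HCl, iPrMgCl, THF, −20 to 0 °C; then 1 M HCl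
Reagents that add atoms: N,O-dimethylhydroxylamine hydrochloride, CNOC.Cl
Why: Ester aminolysis by the chloromagnesium amide (Weinreb amide formation), which at low temperature does not enolize the silyloxy-bearing centre or exchange the electron-rich aryl bromide.

**Step 11**
Reactants: 7 8-ethynyl-3,5,7,3',4'-penta-O-benzylepicatechin; 15 (2R)-3-[2,4-bis(benzyloxy)-6-bromophenyl]-2-[(tert-butyldimethylsilyl)oxy]-N-methoxy-N-methylpropanamide
Product: 18 (2R)-1-[2,4-bis(benzyloxy)-6-bromophenyl]-2-[(tert-butyldimethylsilyl)oxy]-5-(3,5,7,3',4'-penta-O-benzylepicatechin-8-yl)pent-4-yn-3-one, via lithium acetylide 16 (not isolated), via lithium hemiaminal 17 (not isolated)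
Conditions: n-BuLi (1.0 equiv on a slight excess of 7), THF, −78 °C; then 15, −78 to −20 °C; then cold 1 M HCl
Reagents that add atoms: none
Why: Weinreb ketone synthesis; the weakly basic acetylide adds once, the chelated tetrahedral adduct 17 blocks over-addition and releases the ynone only on work-up, so the C3 centre is not enolized.

**Step 12**
Reactants: 19 biacetyl
Product: 20 2,3-bis[(tert-butyldimethylsilyl)oxy]buta-1,3-diene
Conditions: TBSOTf (2.3 equiv), Et3N, CH2Cl2, 0 °C to rt
Reagents that add atoms: tert-butyldimethylsilyl triflate, CC(C)(C)[Si](C)(C)OS(=O)(=O)C(F)(F)F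
Why: Double soft enolization and O-silylation of the 1,2-diketone; the tert-butyldimethylsilyl ethers are chosen over trimethylsilyl so that the diene tolerates long heating and the later catechol ethers tolerate chromatography, hydride and phosphate base.

**Step 13**
Reactants: 18 (2R)-1-[2,4-bis(benzyloxy)-6-bromophenyl]-2-[(tert-butyldimethylsilyl)oxy]-5-(3,5,7,3',4'-penta-O-benzylepicatechin-8-yl)pent-4-yn-3-one; 20 2,3-bis[(tert-butyldimethylsilyl)oxy]buta-1,3-diene
Product: 21 (2R)-1-[4,5-bis[(tert-butyldimethylsilyl)oxy]-2-(3,5,7,3',4'-penta-O-benzylepicatechin-8-yl)cyclohexa-1,4-dien-1-yl]-3-[2,4-bis(benzyloxy)-6-bromophenyl]-2-[(tert-butyldimethylsilyl)oxy]propan-1-one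
Conditions: 20 (5 equiv), BHT (5 mol %), o-xylene, 140 °C, sealed tube, argon
Reagents that add atoms: none
Why: A concerted, thermally allowed normal-demand [4+2] cycloaddition is expected, in which the HOMO of the bis(silyloxy)diene 20 meets the LUMO of ynone 18, lowered by the C2 carbonyl, and the bonds C1'–C2' and C5'–C6' form in one suprafacial event. The closest known reaction type is the Diels–Alder benzannulation of acetylenic ketones and aryl propiolates with 2-silyloxy- and 2,3-bis(silyloxy)butadienes, used to reach hindered biaryls after dehydrogenation. Ring B closes as a six-membered carbocycle by intermolecular cycloaddition, both ring bonds being new, and emerges as a cyclohexa-1,4-diene two hydrogens short of aromatic. No stereocentre is created; the C3 silyloxy centre next to the carbonyl is the only one at risk, and the neutral medium free of acid and base should leave it unenolized. The step needs chemoselectivity and periselectivity but no regioselectivity: the diene is C2-symmetric, the ynone is the only activated π bond, and the absence of a Lewis acid keeps the silyl enol ethers from Mukaiyama–Michael addition. Because the dienophile is a rod-like alkyne, the doubly ortho-oxygenated ring D can turn perpendicular to the forming ring, so the crowded C6'–C8 junction is in place before ring B exists.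

**Step 14**
Reactants: 21 the cyclohexa-1,4-diene adduct
Product: 22 (2R)-1-[4,5-bis[(tert-butyldimethylsilyl)oxy]-2-(3,5,7,3',4'-penta-O-benzylepicatechin-8-yl)phenyl]-3-[2,4-bis(benzyloxy)-6-bromophenyl]-2-[(tert-butyldimethylsilyl)oxy]propan-1-one
Conditions: DDQ (1.05 equiv), PhH, 5 °C to rt, short reaction time
Reagents that add atoms: none
Why: Dehydrogenative aromatization: DDQ abstracts hydride from a doubly allylic CH2 activated by the enol ether and proton loss gives the catechol bis(silyl ether); this should be much faster than the known DDQ oxidation at C4 of benzylated flavans, which the stoichiometric charge and low temperature hold back.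

**Step 15**
Reactants: 22 the ring-B aryl ketone
Product: 23 (1R,2R)-1-[4,5-bis[(tert-butyldimethylsilyl)oxy]-2-(3,5,7,3',4'-penta-O-benzylepicatechin-8-yl)phenyl]-3-[2,4-bis(benzyloxy)-6-bromophenyl]-2-[(tert-butyldimethylsilyl)oxy]propan-1-ol
Conditions: LiBH(s-Bu)3, THF, −78 °C; then AcOH, −78 °C
Reagents that add atoms: none
Why: Felkin–Anh (polar, non-chelated) reduction: the bulky hydride attacks anti to the C3–OSi bond and past the C3 hydrogen, so the C3 centre sets C2 as R and gives the syn alcohol; the cold acidic quench prevents silyl migration in the lithium alkoxide.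

**Step 16**
Reactants: 23 the syn (1R,2R) alcohol
Product: 24 (2R,3R)-5,7-bis(benzyloxy)-3-[(tert-butyldimethylsilyl)oxy]-2-[4,5-bis[(tert-butyldimethylsilyl)oxy]-2-(3,5,7,3',4'-penta-O-benzylepicatechin-8-yl)phenyl]chromane
Conditions: Pd(OAc)2 (5 mol %), 2-(di-tert-butylphosphino)-1,1'-binaphthyl (6 mol %), K3PO4, PhMe, 80 °C
Reagents that add atoms: none
Why: Intramolecular Buchwald–Hartwig C–O coupling closes the six-membered ring C by reductive elimination from an arylpalladium alkoxide; the C2–O bond is not broken, so C2 keeps its configuration and the 2,3-cis flavan results.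

**Step 17**
Reactants: 24 the fully protected biflavan
Product: 25 (2R,3R)-5,7-bis(benzyloxy)-2-[4,5-dihydroxy-2-(3,5,7,3',4'-penta-O-benzylepicatechin-8-yl)phenyl]chroman-3-ol
Conditions: HF·pyridine, pyridine/THF, 0 °C to rt, argon
Reagents that add atoms: none
Why: Fluoride-mediated desilylation removes the two aryl and the one secondary silyl ether under non-basic conditions, which avoids base-induced C2 epimerization and catechol oxidation.

**Step 18**
Reactants: 25 the hepta-O-benzyl biflavan
Product: 26 the target, (2R,3R)-2-[2-((2R,3R)-epicatechin-8-yl)-4,5-dihydroxyphenyl]chromane-3,5,7-triol (CNP0353739.3)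
Conditions: H2 (1 atm), Pd(OH)2/C, THF/MeOH, rt; work-up under argon
Reagents that add atoms: none
Why: Catalytic hydrogenolysis cleaves all seven benzyl ethers, as is routine for benzylated flavan-3-ols, without touching the C2–O1 bonds or the stereocentres.

**Compound list**
1 | (−)-epicatechin | Oc1cc(O)c2c(c1)O[C@H](c1ccc(O)c(O)c1)[C@H](O)C2 | starting material
2 | 5,7,3',4'-tetra-O-benzyl-(−)-epicatechin | c1c(OCc4ccccc4)cc(OCc4ccccc4)c3c1O[C@H](c1ccc(OCc4ccccc4)c(OCc4ccccc4)c1)[C@H](O)C3 | intermediate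
3 | 3,5,7,3',4'-penta-O-benzyl-(−)-epicatechin | c1c(OCc4ccccc4)cc(OCc4ccccc4)c3c1O[C@H](c1ccc(OCc4ccccc4)c(OCc4ccccc4)c1)[C@H](OCc4ccccc4)C3 | intermediate
4 | 8-iodo-3,5,7,3',4'-penta-O-benzylepicatechin | Ic1c(OCc4ccccc4)cc(OCc4ccccc4)c3c1O[C@H](c1ccc(OCc4ccccc4)c(OCc4ccccc4)c1)[C@H](OCc4ccccc4)C3 | intermediate
5 | trimethylsilylacetylene | C#C[Si](C)(C)C | starting material
6 | 8-[(trimethylsilyl)ethynyl]-3,5,7,3',4'-penta-O-benzylepicatechin | C[Si](C)(C)C#Cc1c(OCc4ccccc4)cc(OCc4ccccc4)c3c1O[C@H](c1ccc(OCc4ccccc4)c(OCc4ccccc4)c1)[C@H](OCc4ccccc4)C3 | intermediate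
7 | 8-ethynyl-3,5,7,3',4'-penta-O-benzylepicatechin | C#Cc1c(OCc4ccccc4)cc(OCc4ccccc4)c3c1O[C@H](c1ccc(OCc4ccccc4)c(OCc4ccccc4)c1)[C@H](OCc4ccccc4)C3 | intermediate
8 | 5-bromoresorcinol | Oc1cc(O)cc(Br)c1 | starting material
9 | 1,3-bis(benzyloxy)-5-bromobenzene | Brc1cc(OCc2ccccc2)cc(OCc2ccccc2)c1 | intermediate
10 | 1,5-bis(benzyloxy)-3-bromo-2-iodobenzene | Ic1c(Br)cc(OCc2ccccc2)cc1OCc2ccccc2 | intermediate
11 | methyl (R)-glycidate, methyl (2R)-oxirane-2-carboxylate | COC(=O)[C@H]1CO1 | starting material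
12 | [2,4-bis(benzyloxy)-6-bromophenyl]magnesium chloride (formed in the flask) | Cl[Mg]c1c(Br)cc(OCc2ccccc2)cc1OCc2ccccc2 | intermediate
13 | methyl (2R)-3-[2,4-bis(benzyloxy)-6-bromophenyl]-2-hydroxypropanoate | COC(=O)[C@H](O)Cc1c(Br)cc(OCc2ccccc2)cc1OCc2ccccc2 | intermediate
14 | methyl (2R)-3-[2,4-bis(benzyloxy)-6-bromophenyl]-2-[(tert-butyldimethylsilyl)oxy]propanoate | COC(=O)[C@H](O[Si](C)(C)C(C)(C)C)Cc1c(Br)cc(OCc2ccccc2)cc1OCc2ccccc2 | intermediate
15 | (2R)-3-[2,4-bis(benzyloxy)-6-bromophenyl]-2-[(tert-butyldimethylsilyl)oxy]-N-methoxy-N-methylpropanamide | CON(C)C(=O)[C@H](O[Si](C)(C)C(C)(C)C)Cc1c(Br)cc(OCc2ccccc2)cc1OCc2ccccc2 | intermediate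
16 | lithium acetylide of 7 (formed in the flask) | [Li]C#Cc1c(OCc4ccccc4)cc(OCc4ccccc4)c3c1O[C@H](c1ccc(OCc4ccccc4)c(OCc4ccccc4)c1)[C@H](OCc4ccccc4)C3 | intermediate
17 | lithium N-methoxy-N-methyl hemiaminal from 16 and 15 (formed in the flask; hemiaminal carbon undefined, lost on work-up) | [Li]OC(C#Cc1c(OCc4ccccc4)cc(OCc4ccccc4)c3c1O[C@H](c1ccc(OCc4ccccc4)c(OCc4ccccc4)c1)[C@H](OCc4ccccc4)C3)(N(C)OC)[C@H](O[Si](C)(C)C(C)(C)C)Cc1c(Br)cc(OCc4ccccc4)cc1OCc4ccccc4 | intermediate
18 | ynone, (2R)-1-[2,4-bis(benzyloxy)-6-bromophenyl]-2-[(tert-butyldimethylsilyl)oxy]-5-(3,5,7,3',4'-penta-O-benzylepicatechin-8-yl)pent-4-yn-3-one | O=C(C#Cc1c(OCc4ccccc4)cc(OCc4ccccc4)c3c1O[C@H](c1ccc(OCc4ccccc4)c(OCc4ccccc4)c1)[C@H](OCc4ccccc4)C3)[C@H](O[Si](C)(C)C(C)(C)C)Cc1c(Br)cc(OCc4ccccc4)cc1OCc4ccccc4 | intermediate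
19 | biacetyl | CC(=O)C(C)=O | starting material
20 | 2,3-bis[(tert-butyldimethylsilyl)oxy]buta-1,3-diene | C=C(O[Si](C)(C)C(C)(C)C)C(=C)O[Si](C)(C)C(C)(C)C | intermediate
21 | cyclohexa-1,4-diene adduct (ring B two hydrogens short of aromatic) | O=C(C5=C(c1c(OCc4ccccc4)cc(OCc4ccccc4)c3c1O[C@H](c1ccc(OCc4ccccc4)c(OCc4ccccc4)c1)[C@H](OCc4ccccc4)C3)CC(O[Si](C)(C)C(C)(C)C)=C(O[Si](C)(C)C(C)(C)C)C5)[C@H](O[Si](C)(C)C(C)(C)C)Cc1c(Br)cc(OCc4ccccc4)cc1OCc4ccccc4 | intermediate
22 | ring-B aryl ketone, (2R)-configured | O=C(c5cc(O[Si](C)(C)C(C)(C)C)c(O[Si](C)(C)C(C)(C)C)cc5-c1c(OCc4ccccc4)cc(OCc4ccccc4)c3c1O[C@H](c1ccc(OCc4ccccc4)c(OCc4ccccc4)c1)[C@H](OCc4ccccc4)C3)[C@H](O[Si](C)(C)C(C)(C)C)Cc1c(Br)cc(OCc4ccccc4)cc1OCc4ccccc4 | intermediate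
23 | syn (1R,2R) alcohol | O[C@H](c5cc(O[Si](C)(C)C(C)(C)C)c(O[Si](C)(C)C(C)(C)C)cc5-c1c(OCc4ccccc4)cc(OCc4ccccc4)c3c1O[C@H](c1ccc(OCc4ccccc4)c(OCc4ccccc4)c1)[C@H](OCc4ccccc4)C3)[C@H](O[Si](C)(C)C(C)(C)C)Cc1c(Br)cc(OCc4ccccc4)cc1OCc4ccccc4 | intermediate
24 | fully protected biflavan (upper 2R,3R; seven benzyl and three silyl ethers) | O(Cc4ccccc4)c1cc(OCc4ccccc4)c2c(c1)O[C@H](c1cc(O[Si](C)(C)C(C)(C)C)c(O[Si](C)(C)C(C)(C)C)cc1-c1c(OCc4ccccc4)cc(OCc4ccccc4)c3c1O[C@H](c1ccc(OCc4ccccc4)c(OCc4ccccc4)c1)[C@H](OCc4ccccc4)C3)[C@H](O[Si](C)(C)C(C)(C)C)C2 | intermediate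
25 | hepta-O-benzyl biflavan with free upper 3-OH, 3'-OH and 4'-OH | O(Cc4ccccc4)c1cc(OCc4ccccc4)c2c(c1)O[C@H](c1cc(O)c(O)cc1-c1c(OCc4ccccc4)cc(OCc4ccccc4)c3c1O[C@H](c1ccc(OCc4ccccc4)c(OCc4ccccc4)c1)[C@H](OCc4ccccc4)C3)[C@H](O)C2 | intermediate
26 | CNP0353739.3 | Oc1cc(O)c2c(c1)O[C@H](c1cc(O)c(O)cc1-c1c(O)cc(O)c3c1O[C@H](c1ccc(O)c(O)c1)[C@H](O)C3)[C@H](O)C2 | target

**Count**
Total steps: 18. Longest linear sequence: 12 steps (steps 1–5, 11, 13–18; the branch through steps 6–10 is equally long).

**Steps most likely to fail**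

1. Step 13. The cycloaddition may be slower than thermal loss of the diene (desilylation, oligomerization), because the electron-releasing, doubly ortho-substituted ring D raises the ynone LUMO and screens the alkyne.
Fallback: ring B is brought in already aromatic, with the C6'–C8 bond made by cross-coupling and the C2–C1' bond by aryllithium acylation. It sets out from iodide 4 and Weinreb amide 15 and returns at ketone 22. Iodide 4 is exchanged with t-BuLi (2 equiv, THF, −78 °C) to the 8-lithio compound F1 and transmetalated with ZnCl2 to the arylzinc chloride F2. Negishi coupling (Pd(OAc)2, 2-dicyclohexylphosphino-2',6'-dimethoxybiphenyl, THF, 60 °C) with an excess of 1,2-dibromo-4,5-bis[(tert-butyldimethylsilyl)oxy]benzene F3 (from commercial 4,5-dibromobenzene-1,2-diol, TBSCl, imidazole, DMF) should give the biaryl bromide F4. Bromine–lithium exchange (t-BuLi, 2 equiv, Et2O, −78 °C) gives the aryllithium F5. This is added at −78 °C to Weinreb amide 15 and, through the lithium hemiaminal F6, should give ketone 22 on acidic work-up. Steps 4, 5 and 11–14 are then not needed.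

2. Step 16. β-Hydride elimination from the arylpalladium alkoxide may return the ketone with loss of bromine, or base may move the silyl group from O3 to O2, after which O3 would close a five-membered ring.
Fallback: the metal and the bond-forming event are changed to an Ullmann-type etherification, set out from alcohol 23 and returning at 24. Conditions: CuI (20 mol %), 3,4,7,8-tetramethyl-1,10-phenanthroline, Cs2CO3, PhMe, 110 °C. The monovalent copper alkoxide has no ready β-hydride path, and the aryl–oxygen bond forms at copper without a palladium alkoxide.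

3. Step 15. The hindered ketone, twisted by the ortho aryl group, may react sluggishly with the bulky hydride or with poor facial selectivity, and warming invites silyl migration in the alkoxide.
Fallback: control is moved from the substrate to a catalyst by Corey–Bakshi–Shibata reduction, set out from ketone 22 and returning at alcohol 23. Conditions: (R)-2-methyl-CBS-oxazaborolidine (the enantiomer that turns acetophenone into (S)-1-phenylethanol), catecholborane, PhMe, −40 °C. With ring B as the large group the hydride is delivered to the same carbonyl face as in the Felkin–Anh pathway, so catalyst and substrate are matched.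

**Further compounds**
F1 | step 13 | 8-lithio-3,5,7,3',4'-penta-O-benzylepicatechin | [Li]c1c(OCc4ccccc4)cc(OCc4ccccc4)c3c1O[C@H](c1ccc(OCc4ccccc4)c(OCc4ccccc4)c1)[C@H](OCc4ccccc4)C3
F2 | step 13 | (3,5,7,3',4'-penta-O-benzylepicatechin-8-yl)zinc chloride | Cl[Zn]c1c(OCc4ccccc4)cc(OCc4ccccc4)c3c1O[C@H](c1ccc(OCc4ccccc4)c(OCc4ccccc4)c1)[C@H](OCc4ccccc4)C3
F3 | step 13 | 1,2-dibromo-4,5-bis[(tert-butyldimethylsilyl)oxy]benzene | Brc1cc(O[Si](C)(C)C(C)(C)C)c(O[Si](C)(C)C(C)(C)C)cc1Br
F4 | step 13 | 8-{2-bromo-4,5-bis[(tert-butyldimethylsilyl)oxy]phenyl}-3,5,7,3',4'-penta-O-benzylepicatechin | Brc5cc(O[Si](C)(C)C(C)(C)C)c(O[Si](C)(C)C(C)(C)C)cc5-c1c(OCc4ccccc4)cc(OCc4ccccc4)c3c1O[C@H](c1ccc(OCc4ccccc4)c(OCc4ccccc4)c1)[C@H](OCc4ccccc4)C3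
F5 | step 13 | aryllithium from F4 | [Li]c5cc(O[Si](C)(C)C(C)(C)C)c(O[Si](C)(C)C(C)(C)C)cc5-c1c(OCc4ccccc4)cc(OCc4ccccc4)c3c1O[C@H](c1ccc(OCc4ccccc4)c(OCc4ccccc4)c1)[C@H](OCc4ccccc4)C3
F6 | step 13 | lithium N-methoxy-N-methyl hemiaminal from F5 and 15 | [Li]OC(c5cc(O[Si](C)(C)C(C)(C)C)c(O[Si](C)(C)C(C)(C)C)cc5-c1c(OCc4ccccc4)cc(OCc4ccccc4)c3c1O[C@H](c1ccc(OCc4ccccc4)c(OCc4ccccc4)c1)[C@H](OCc4ccccc4)C3)(N(C)OC)[C@H](O[Si](C)(C)C(C)(C)C)Cc1c(Br)cc(OCc4ccccc4)cc1OCc4ccccc4
F0 | step 16 | none | none
F0 | step 15 | none | none
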